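Ring C is disconnected across O1–C8a and C2–C3, which splits the target into 4-(benzyloxy)benzaldehyde (C2 and O1) and a 2-fluoroaryl alkoxymethyl ketone (C3, C4 and ring A). The key step exploits the C4 carbonyl, which makes C3 nucleophilic as an enolate and, through ring A, makes the ortho carbon C8a a vinylogous acyl fluoride: aldol addition and intramolecular SNAr close ring C in one formal [4+2] annulation and set the 2,3-trans relationship under thermodynamic control. O3 carries an enantiopure 1-(4-methoxyphenyl)ethyl group, which turns the absolute sense of ring closure into a diastereomeric relationship, so the (2R,3R) product is isolated pure; acidolysis, acetylation and hydrogenolysis then deliver the 3-O-acetate.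

Key step: step 5

Assumption: no facial bias from the auxiliary is counted on in step 5, where its only role is to make the two senses of trans ring closure diastereomeric and hence separable; locants O1, C2 to C4, C4a, C5 to C8, C8a and rings A, B, C follow flavanone numbering.

Step 1
Reactants: 1 2,6-dibromo-4-fluorophenol
Product: 2 1,3-dibromo-5-fluoro-2-methoxybenzene
Conditions: MeI, K2CO3, acetone, 56 °C
Reagents that add atoms: iodomethane, CI
Why: Williamson O-methylation of the acidic 2,6-dibromophenoxide, an SN2 reaction with no competing nucleophilic site.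

Step 2
Reactants: 2 1,3-dibromo-5-fluoro-2-methoxybenzene
Product: 3 1,3-bis(benzyloxy)-5-fluoro-2-methoxybenzene
Conditions: BnOH, CuI (cat.), 3,4,7,8-tetramethyl-1,10-phenanthroline (cat.), Cs2CO3, toluene, 110 °C
Reagents that add atoms: benzyl alcohol, OCc1ccccc1
Why: Ullmann-type copper-catalysed C–O coupling of both aryl bromides with the primary alcohol, in which the C–F bond stays intact because it is inert to copper and has no activating group for SNAr.

Step 3
Reactants: 4 (S)-1-(4-methoxyphenyl)ethanol; 5 2-chloro-N-methoxy-N-methylacetamide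
Product: 6 N-methoxy-2-[(1S)-1-(4-methoxyphenyl)ethoxy]-N-methylacetamide
Conditions: NaH, THF, 0 °C; then 5, Bu4NI (cat.), 0 → 25 °C
Reagents that add atoms: none
Why: Williamson ether synthesis by SN2 displacement of the activated α-chloro amide chloride by the sodium alkoxide of 4, which leaves the stereocentre of 4 untouched (S retained) because its C–O bond is not broken.

Step 4
Reactants: 3 1,3-bis(benzyloxy)-5-fluoro-2-methoxybenzene; 6 N-methoxy-2-[(1S)-1-(4-methoxyphenyl)ethoxy]-N-methylacetamide
Product: 8 1-[2,4-bis(benzyloxy)-6-fluoro-3-methoxyphenyl]-2-[(1S)-1-(4-methoxyphenyl)ethoxy]ethan-1-one, via aryllithium 7 (not isolated)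
Conditions: n-BuLi, THF, −78 °C; then 6, −78 °C; then H2O
Reagents that add atoms: none
Why: Directed ortho-lithiation at the only kind of ring C–H (flanked and acidified by F and OBn) followed by Weinreb ketone synthesis, in which the chelated tetrahedral adduct stops over-addition and −78 °C prevents loss of LiF to an aryne.

Step 5
Reactants: 8 1-[2,4-bis(benzyloxy)-6-fluoro-3-methoxyphenyl]-2-[(1S)-1-(4-methoxyphenyl)ethoxy]ethan-1-one; 9 4-(benzyloxy)benzaldehyde
Product: 11 (2R,3R)-5,7-bis(benzyloxy)-2-[4-(benzyloxy)phenyl]-6-methoxy-3-[(1S)-1-(4-methoxyphenyl)ethoxy]-2,3-dihydro-4H-chromen-4-one, via potassium aldolate 10 (not isolated)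
Conditions: KN(SiMe3)2 (1 equiv), 18-crown-6, THF, −78 °C; then 9, −78 → 40 °C; SiO2 chromatography
Reagents that add atoms: none
Why: Domino aldol addition/intramolecular SNAr: the potassium enolate of 8 adds through C3 to the aldehyde carbon of 9 (C2–C3 bond) to give aldolate 10, whose alkoxide oxygen O1 attacks C8a, made a vinylogous acyl fluoride by the ortho C4 carbonyl, and the Meisenheimer-type enolate expels fluoride (O1–C8a bond). The closest known reaction types are the aldol addition of α-alkoxy aryl ketone enolates to aromatic aldehydes and the SNAr cyclisation of β-hydroxy ketone alkoxides onto 2-fluoroaryl ketones to chroman-4-ones, here run as one formal [4+2] annulation. Ring C closes in a six-membered addition–elimination mode, 6-endo-trig with respect to the C8a=C4a–C4=O unit. The aldol is reversible and C3 of the product is epimerised by the alkoxide and fluoride present, so C2 and C3 are set relative to each other under thermodynamic control with the C2 aryl and C3 alkoxy groups both equatorial (2,3-trans). Their absolute sense is not induced but resolved: the S centre of the auxiliary on O3 turns the two mirror-image senses of trans ring closure into a diastereomeric relationship, so that (2R,3R)-11 is isolated pure by chromatography or crystallisation, and the residual fraction can be re-equilibrated with base through reversible E1cB opening of ring C. The step needs ring closure to outrun E1cB dehydration of 10 and needs a single site of substitution, which the use of one equivalent of base (no free base left to remove the C3 proton of 10) and the single fluoride ortho to the ketone should secure.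

Step 6
Reactants: 11 (2R,3R)-5,7-bis(benzyloxy)-2-[4-(benzyloxy)phenyl]-6-methoxy-3-[(1S)-1-(4-methoxyphenyl)ethoxy]-2,3-dihydro-4H-chromen-4-one
Product: 12 (2R,3R)-5,7-bis(benzyloxy)-2-[4-(benzyloxy)phenyl]-3-hydroxy-6-methoxy-2,3-dihydro-4H-chromen-4-one
Conditions: TFA, anisole, CH2Cl2, 0 °C
Reagents that add atoms: none
Why: Acidolysis (SN1) of the secondary 4-methoxybenzylic ether with Friedel–Crafts capture of the cation by anisole, which spares the aryl benzyl ethers and leaves C2 and C3 untouched because the C3–O bond is not broken.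

Step 7
Reactants: 12 (2R,3R)-5,7-bis(benzyloxy)-2-[4-(benzyloxy)phenyl]-3-hydroxy-6-methoxy-2,3-dihydro-4H-chromen-4-one
Product: 13 (2R,3R)-5,7-bis(benzyloxy)-2-[4-(benzyloxy)phenyl]-6-methoxy-4-oxo-3,4-dihydro-2H-chromen-3-yl acetate
Conditions: Ac2O, pyridine, DMAP (cat.), CH2Cl2, 0 → 25 °C
Reagents that add atoms: acetic anhydride, CC(=O)OC(C)=O
Why: DMAP-catalysed acylation (Steglich-type acyl transfer) of the only free hydroxyl under amine-base conditions too mild to open ring C, with the trans isomer being the thermodynamic one at the only epimerisable centre C3.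

Step 8
Reactants: 13 (2R,3R)-5,7-bis(benzyloxy)-2-[4-(benzyloxy)phenyl]-6-methoxy-4-oxo-3,4-dihydro-2H-chromen-3-yl acetate
Product: 14 6-methoxyaromadendrin 3-O-acetate [(2R,3R)-5,7-dihydroxy-2-(4-hydroxyphenyl)-6-methoxy-4-oxo-3,4-dihydro-2H-chromen-3-yl acetate]
Conditions: H2 (1 atm), Pd/C, EtOAc, 25 °C
Reagents that add atoms: none
Why: Heterogeneous hydrogenolysis of the three aryl benzyl ethers under neutral conditions, which leaves the aliphatic acetate, the ketone and both stereocentres untouched.

Compound list

1 | 2,6-dibromo-4-fluorophenol | Oc1c(Br)cc(F)cc1Br | starting material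
2 | 1,3-dibromo-5-fluoro-2-methoxybenzene | COc1c(Br)cc(F)cc1Br | intermediate
3 | 1,3-bis(benzyloxy)-5-fluoro-2-methoxybenzene | COc1c(OCc2ccccc2)cc(F)cc1OCc1ccccc1 | intermediate
4 | (S)-1-(4-methoxyphenyl)ethanol | C[C@H](O)c1ccc(OC)cc1 | starting material
5 | 2-chloro-N-methoxy-N-methylacetamide | CON(C)C(=O)CCl | starting material
6 | N-methoxy-2-[(1S)-1-(4-methoxyphenyl)ethoxy]-N-methylacetamide | CON(C)C(=O)CO[C@@H](C)c1ccc(OC)cc1 | intermediate
7 | [2,4-bis(benzyloxy)-6-fluoro-3-methoxyphenyl]lithium (not isolated) | [Li]c1c(F)cc(OCc2ccccc2)c(OC)c1OCc1ccccc1 | intermediate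
8 | 1-[2,4-bis(benzyloxy)-6-fluoro-3-methoxyphenyl]-2-[(1S)-1-(4-methoxyphenyl)ethoxy]ethan-1-one | COc1c(OCc2ccccc2)cc(F)c(C(=O)CO[C@@H](C)c2ccc(OC)cc2)c1OCc1ccccc1 | intermediate
9 | 4-(benzyloxy)benzaldehyde | O=Cc1ccc(OCc2ccccc2)cc1 | starting material
10 | potassium (1R,2R)-3-[2,4-bis(benzyloxy)-6-fluoro-3-methoxyphenyl]-1-[4-(benzyloxy)phenyl]-2-[(1S)-1-(4-methoxyphenyl)ethoxy]-3-oxopropan-1-olate (not isolated; the aldolate stereoisomers interconvert by retro-aldol and the one shown closes to 11) | COc1c(OCc2ccccc2)cc(F)c(C(=O)[C@H](O[C@@H](C)c2ccc(OC)cc2)[C@H]([O-])c2ccc(OCc3ccccc3)cc2)c1OCc1ccccc1.[K+] | intermediate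
11 | (2R,3R)-5,7-bis(benzyloxy)-2-[4-(benzyloxy)phenyl]-6-methoxy-3-[(1S)-1-(4-methoxyphenyl)ethoxy]-2,3-dihydro-4H-chromen-4-one | COc1c(OCc3ccccc3)cc2c(c1OCc1ccccc1)C(=O)[C@H](O[C@@H](C)c1ccc(OC)cc1)[C@@H](c1ccc(OCc3ccccc3)cc1)O2 | intermediate
12 | (2R,3R)-5,7-bis(benzyloxy)-2-[4-(benzyloxy)phenyl]-3-hydroxy-6-methoxy-2,3-dihydro-4H-chromen-4-one | COc1c(OCc3ccccc3)cc2c(c1OCc1ccccc1)C(=O)[C@H](O)[C@@H](c1ccc(OCc3ccccc3)cc1)O2 | intermediate
13 | (2R,3R)-5,7-bis(benzyloxy)-2-[4-(benzyloxy)phenyl]-6-methoxy-4-oxo-3,4-dihydro-2H-chromen-3-yl acetate | COc1c(OCc3ccccc3)cc2c(c1OCc1ccccc1)C(=O)[C@H](OC(C)=O)[C@@H](c1ccc(OCc3ccccc3)cc1)O2 | intermediate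
14 | 6-methoxyaromadendrin 3-O-acetate [(2R,3R)-5,7-dihydroxy-2-(4-hydroxyphenyl)-6-methoxy-4-oxo-3,4-dihydro-2H-chromen-3-yl acetate] | COc1c(O)cc2c(c1O)C(=O)[C@H](OC(C)=O)[C@@H](c1ccc(O)cc1)O2 | target

Total steps: 8. Longest linear sequence: 7 steps (steps 1, 2, 4, 5, 6, 7, 8).

Steps most likely to fail

Step 5. Ring closure may be too slow on the electron-rich ring A (the C6 methoxy group is para to fluorine and the C4 carbonyl is twisted by its two ortho substituents), so that E1cB dehydration of the aldolate or self-condensation of the enolate takes over. In addition, because the auxiliary does not bias the sense of ring closure, at most half of the ring-closed material per pass has the required configuration, and the diastereomer separation that fixes it may be inefficient. The fallback reverses the polarity of the ring-closing C–O bond and uses classical flavanone chemistry. Setting out from 8, the fluoride is exchanged for hydroxyl under weakly basic conditions that do not enolise the ketone (acetohydroxamic acid, K2CO3, DMSO, 80 °C) to give the phenol 1-[2,4-bis(benzyloxy)-6-hydroxy-3-methoxyphenyl]-2-[(1S)-1-(4-methoxyphenyl)ethoxy]ethan-1-one F1. Claisen–Schmidt condensation of this phenol with 9 (KOH, EtOH, 25 °C) should give (2Z)-1-[2,4-bis(benzyloxy)-6-hydroxy-3-methoxyphenyl]-3-[4-(benzyloxy)phenyl]-2-[(1S)-1-(4-methoxyphenyl)ethoxy]prop-2-en-1-one F2. Oxa-Michael cyclisation of this chalcone (NaOAc, EtOH, reflux), again under thermodynamic 2,3-trans control, comes back to the route at 11 after the same diastereomer separation.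

Step 2. The second C–O coupling next to the methoxy group may stall, or hydrodebromination by the alcohol may compete. The fallback separates C–O bond formation from benzylation. Setting out from 2, palladium-catalysed double hydroxylation (Pd2(dba)3, t-BuXPhos, KOH, 1,4-dioxane–H2O, 100 °C) should give 5-fluoro-2-methoxybenzene-1,3-diol F3, and Williamson benzylation (BnBr, K2CO3, DMF, 60 °C) comes back to the route at 3.

Step 4. Deprotonation of a benzylic OCH2 group (followed by Wittig rearrangement) may compete with ring lithiation, or the aryllithium may lose LiF to an aryne before it is acylated. The fallback replaces deprotonation by halogen–metal exchange on a more stable organomagnesium species. Setting out from 3, electrophilic bromination (NBS, MeCN, 0 °C) at the same activated position should give 1,3-bis(benzyloxy)-4-bromo-5-fluoro-2-methoxybenzene F4. Bromine–magnesium exchange (i-PrMgCl·LiCl, THF, −20 °C) gives [2,4-bis(benzyloxy)-6-fluoro-3-methoxyphenyl]magnesium chloride F5, and its acylation with 6 comes back to the route at 8.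

Further compounds

F1 | step 5 | 1-[2,4-bis(benzyloxy)-6-hydroxy-3-methoxyphenyl]-2-[(1S)-1-(4-methoxyphenyl)ethoxy]ethan-1-one | COc1c(OCc2ccccc2)cc(O)c(C(=O)CO[C@@H](C)c2ccc(OC)cc2)c1OCc1ccccc1
F2 | step 5 | (2Z)-1-[2,4-bis(benzyloxy)-6-hydroxy-3-methoxyphenyl]-3-[4-(benzyloxy)phenyl]-2-[(1S)-1-(4-methoxyphenyl)ethoxy]prop-2-en-1-one | COc1c(OCc2ccccc2)cc(O)c(C(=O)/C(O[C@@H](C)c2ccc(OC)cc2)=C/c2ccc(OCc3ccccc3)cc2)c1OCc1ccccc1
F3 | step 2 | 5-fluoro-2-methoxybenzene-1,3-diol | COc1c(O)cc(F)cc1O
F4 | step 4 | 1,3-bis(benzyloxy)-4-bromo-5-fluoro-2-methoxybenzene | COc1c(OCc2ccccc2)cc(F)c(Br)c1OCc1ccccc1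
F5 | step 4 | [2,4-bis(benzyloxy)-6-fluoro-3-methoxyphenyl]magnesium chloride | Cl[Mg]c1c(F)cc(OCc2ccccc2)c(OC)c1OCc1ccccc1
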